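## Structural features

The target 33 is an isoflavan quinone. Aromatic ring A is fused through the C4a–C8a bond to the dihydropyran ring C (O1, C2, C3, C4), and C3 carries ring B, a 2-hydroxy-1,4-benzoquinone, through the C3–C1' bond. Ring A is a fully differentiated phloroglucinol-type ring: ring oxygen O1 at C8a, hydrogen at C8, methoxy at C7, a C-prenyl group at C6 and a second methoxy at C5. Ring B has carbonyl groups at C2' and C5', the acidic hydroxyl at C4', a second prenyl group at C3' and hydrogen at C6'. C3 is the only stereocentre (R) and has no stereogenic neighbour, so it must be set absolutely; once ring B is a quinone, its hydrogen is vinylogously acidic (γ to the C5' carbonyl through C1'=C6'). The fragile groups are the two trisubstituted prenyl alkenes (acid, electrophilic halogen, hydrogenation, strong oxidants), the hydroxyquinone (base, nucleophiles, reductants) and the very electron-rich ring A. The real difficulty is the unambiguous placement of O1, the C7 methoxy group, the C6 prenyl group and the C5 oxygen on ring A while ring C and C3 are in place. The key step uses the fact that O1–C8a, C8–H, C7–OMe and C6–prenyl map onto C6, C5, C4 and C3 of a 6-alkoxy-4-methoxy-3-prenyl-2-pyranone. Ring A then lacks only C4a and C5, which an alkyne tethered through O1–C2–C3–C4 supplies while closing ring C; a boron substituent on the distal alkyne carbon is the latent C5 oxygen.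

## Logic of the disconnections

33 ⇒ 32. Only the O4'–H bond is changed: the hydroxyl of ring B is traced back to an O4'–CH3 ether. The free hydroxyquinone is acidic, chelating and base-sensitive, so it should exist only after the last step, whereas 32 is neutral. The forward hydrolysis must be brief and cold, because C3–H is vinylogously acidic once ring B is a quinone.

32 ⇒ 31. The two C=O bonds at C2' and C5' are traced back to two aryl C–O–CH3 groups. Ring B then travels as a robust arene through every organometallic, basic and thermal step, and the quinone problem shrinks to one late oxidation. The oxidant must select ring B (1,2,4-trioxygenated, with a para pair of ethers) over ring A (1,3,5-trioxygenated, no para pair) and spare two prenyl groups.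

31 ⇒ 30 ⇒ 29. The O5–CH3 bond and then the C5–O bond are cut, leaving a C5–B bond. Boron is the heteroatom that a cycloaddition can deliver to C5 with full positional control, and its oxidation is regiospecific. The forward steps need an oxidant that attacks boron but not the alkenes, and a methylation of a phenol flanked on both sides.

29 ⇒ 27 (key disconnection). The bonds C4a–C8a and C5–C6 are cut and a –C(=O)–O– bridge is put back between C6 and C8a. Rings A and C disappear together; the contiguous O1/H/OMe/prenyl pattern of ring A becomes the substitution pattern of a monocyclic diene, and C4a and C5 become a boron-capped alkyne. The forward step must be purely thermal, intramolecular and regiochemically locked by the O1–C2–C3–C4 tether; it creates no stereocentre and must leave C3 alone.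

27 ⇒ 26. The C(sp)–B bond is cut. Boron is introduced immediately before the cycloaddition, so that the hydrolytically labile alkynylboronate never meets alkoxide, hydride or chromatography. This requires a neutral, catalytic borylation that distinguishes the alkyne C–H bond from two alkenes and a lactone.

26 ⇒ 16 + 24. The C8a–O1 bond (the enol ether bond at C6 of the heterocycle) is cut. This is the point of convergence: ring B with C2, C3, C4 and the alkyne sits in 16, and the future ring-A periphery sits in 24. The alkoxide of 16 must substitute chloride at C6 and not open the lactone at its carbonyl, since only direct substitution keeps the prenyl group next to the lactone carbonyl, that is, at the future C6.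

24 ⇒ 23 ⇒ 20 ⇒ 17. The O–CH3 bond at C4, the C3–CH2 bond of the prenyl group and finally the heterocycle itself are cut; the ring arises from two molecules of 17. Chlorine is fixed at C6 when the ring is made, before the prenyl group enters. In 20 only C3 (between the lactone carbonyl and the enol oxygen) is nucleophilic, so prenylation cannot go to C5 and the relative positions of Cl, OMe and prenyl are settled by construction. The prenylation must be C- rather than O-selective and must not touch C6–Cl.

16 ⇒ 15 ⇒ 12 + 13. The C3–C4 bond is cut, and C2 is adjusted from the acyl to the alcohol oxidation level. The only stereocentre is made here, by alkylation of an enolate that carries 10 as controller. Because the aryl group outranks the incoming propargyl group, the R descriptor at C3 requires the 4R enantiomer of 10. The step needs a Z-enolate formed at low temperature and a reduction that does not epimerise the α-aryl centre.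

12 ⇒ 9 + 10, and 9 ⇒ 8 ⇒ 6. The N–acyl bond is cut, and the CH2–CO2H carbon–carbon bond of 9 is traced through a nitrile to the aldehyde carbon of 6. A one-carbon homologation is chosen because a formyl group is what electrophilic substitution can place at C1' in the presence of a prenyl group. Neither step may use acid strong enough to hydrate or cyclise the alkene.

6 ⇒ 4 ⇒ 1 + 2. The C1'–CHO bond and the C3'–CH2 bond are cut. The two carbon substituents of ring B enter by complementary selectivities: metalation of 1 at the only position between two methoxy groups (C3'), then electrophilic substitution para to a methoxy group (C1'). The reverse order is not possible, and the formylation must tolerate the alkene.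

## Other disconnections considered

Alternative 1: The cut is at the two aryl–CH2 bonds of the prenyl groups (C6–CH2 on ring A, C3'–CH2 on ring B), leading back to the bis(2-methylbut-3-en-2-yl) ether A1 of a prenyl-free isoflavan.
- Forward step: A1 would be heated (about 180 °C, N,N-diethylaniline) so that two aromatic Claisen rearrangements deliver each allyl unit, with allylic inversion, to the single free ortho position of its oxygen, giving the diphenol A2.
- In favour: the rearrangement is established chemistry, the regiochemistry is dictated by the blocked second ortho positions (C4a and C5'), and both acid-sensitive prenyl groups appear late.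
- Against: the step closes no ring and sets no stereocentre. Rings A and C, C3 and a five-fold differentiated oxygen pattern (three methyl ethers, two tertiary allyl ethers on hindered phenols) must all be made beforehand. Tertiary allyl aryl ethers tend to lose isoprene on heating, and an ortho-prenyl phenol such as A2 can cyclise to a chroman.
- Comparison: methylating both phenols of A2 would give 31, after which the last two steps of the chosen route apply, so the endgames are equal. On mechanism the alternative is the better founded plan, since nothing in it is new. On structure the chosen cycloaddition achieves more (two rings and the whole ring-A pattern against two C–C bonds). On step economy the alternative should be longer, because the core it decorates still needs its own asymmetric synthesis and extra protecting-group operations.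

Alternative 2: The cut is at C4a–C5 and C8–C8a (C5–C6 then forms in an electrocyclisation), with ring C left open at O1–C2.
- Forward step: the cyclobutenone A3 would open thermally to a vinylketene and add to the siloxyalkyne A4 in a [2+2] fashion; the new cyclobutenone would open and close (6π) to the phenol A5 (Danheiser benzannulation).
- In favour: it is a known, convergent benzannulation, regiospecific by mechanism; it delivers the C5 oxygen directly as a phenol, with no boron-to-oxygen exchange; and A4 has the carbon skeleton of 16.
- Against: ring C is not formed, so silyl protection, desilylation and a Mitsunobu closure are added. A3 is a strained, base- and heat-sensitive enone that needs its own preparation, and siloxyalkynes are hydrolytically delicate.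
- Comparison: on mechanism the alternative is better precedented, and for that reason it is kept as the fallback for step 13. On structure the chosen step closes both rings in one operation and needs no protecting group. On step economy the two are about equal from 16 onward: six operations to 31 plus the preparation of A3, against five operations plus three for 24.

Alternative 3: The cut is at C1'–C2' of ring B. The methoxyquinone A9, identical with 32, is traced to the 4-alkynyl-4-hydroxycyclobutenone A8, made by adding the lithium acetylide of the ethynylchroman A7 to the more electrophilic carbonyl of the cyclobutenedione A6.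
- Forward step: thermolysis of A8 (about 110 to 140 °C) would open the four-membered ring to an enynyl ketene whose ketene carbon bonds to the distal alkyne carbon; hydrogen transfer in the resulting diradical gives the quinone (Moore rearrangement).
- In favour: ring B is born at the quinone oxidation level with its substituents placed by the dione, so no oxidant ever meets ring A or the prenyl groups. On this point it is better than step 16 of the chosen route. The rearrangement itself is known.
- Against: it builds the easy ring and leaves the hard one, because A7 already contains rings A and C with the full ring-A pattern. C3 becomes a propargylic stereocentre next to the ketene and diradical intermediates, which endangers its configuration. Closure to a five-membered alkylidenecyclopentenedione competes when the alkyne substituent is an alkyl group. A6 needs its own preparation, and the final hydrolysis is still required.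
- Comparison: the endgame after A9 is the same single step (equal). On mechanism the alternative is known chemistry but carries a real selectivity and stereochemical hazard. On step economy it should be longer, because it adds A6 and the acetylide chemistry to an unsolved ring A.

Key step: step 13

Abbreviations: prenyl = 3-methylbut-2-en-1-yl; Ar = 2,4,5-trimethoxy-3-prenylphenyl (ring B before oxidation; attachment carbon = C1').

Remark on the chemistry: atom mapping of 27 and 29 onto 33 needs no change (pyranone C6/C5/C4/C3 become C8a/C8/C7/C6; the alkyne carbons become C4a and C5). C3 is R throughout (C2 > C1' > C4 > H), which requires the (4R)-auxiliary 10.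

## Route

Step 1
Reactants: 1 1,2,4-trimethoxybenzene; 2 1-bromo-3-methylbut-2-ene (prenyl bromide)
Product: 4 1,2,4-trimethoxy-3-prenylbenzene, via aryllithium 3 (not isolated)
Conditions: n-BuLi, THF, 0 to 25 °C; then CuI (10 mol%), 2, −78 to 0 °C
Reagents that add atoms: none
Why: Directed ortho-metalation of 1 occurs at C3, the only position flanked by two methoxy groups; copper-catalysed alkylation of 3 at the primary carbon of the allylic bromide (SN2 rather than SN2') should give the linear prenyl arene.

Step 2
Reactants: 4 1,2,4-trimethoxy-3-prenylbenzene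
Product: 6 2,4,5-trimethoxy-3-prenylbenzaldehyde, via iminium chloride 5 (not isolated)
Conditions: POCl3, DMF, 0 to 40 °C; then aq NaOAc, 25 °C
Reagents that add atoms: N,N-dimethylformamide, CN(C)C=O; water, O
Why: Vilsmeier–Haack formylation, an electrophilic aromatic substitution; C5 of 4 (para to the C2 methoxy group, ortho to the C4 methoxy group) is the most activated free position and is complementary to the metalation site of step 1. The weakly electrophilic chloroiminium ion and a buffered hydrolysis should leave the prenyl alkene alone.

Step 3
Reactants: 6 2,4,5-trimethoxy-3-prenylbenzaldehyde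
Product: 8 Ar-acetonitrile, via N-formyl enamine 7 (not isolated)
Conditions: TosMIC, KOt-Bu, DME, −35 °C; then MeOH, 65 °C
Reagents that add atoms: tosylmethyl isocyanide, [C-]#[N+]CS(=O)(=O)c1ccc(C)cc1
Why: Van Leusen reductive cyanation: the TosMIC anion adds to the aldehyde, the oxazoline opens to 7, and methanolysis removes the formyl group and sulfinate to leave the one-carbon-homologated nitrile. No acid or oxidant touches the prenyl group.

Step 4
Reactants: 8 Ar-acetonitrile
Product: 9 Ar-acetic acid
Conditions: NaOH, EtOH/H2O, 85 °C; then 1 M HCl, 0 °C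
Reagents that add atoms: sodium hydroxide, [Na+].[OH-]; water, O
Why: Alkaline nitrile hydrolysis through the primary amide; methyl ethers and the isolated alkene are inert to hot hydroxide, and cold, brief acidification avoids hydration of the prenyl group.

Step 5
Reactants: 9 Ar-acetic acid; 10 (4R)-4-benzyl-1,3-oxazolidin-2-one
Product: 12 (4R)-4-benzyl-3-(Ar-acetyl)-1,3-oxazolidin-2-one, via mixed pivalic anhydride 11 (not isolated)
Conditions: PivCl, Et3N, THF, −20 °C; then 10, LiCl, 25 °C
Reagents that add atoms: none
Why: N-Acylation of the oxazolidinone through the mixed pivalic anhydride under LiCl/Et3N activation; the hindered pivaloyl carbonyl directs attack to the arylacetyl carbonyl.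

Step 6
Reactants: 12 (4R)-4-benzyl-3-(Ar-acetyl)-1,3-oxazolidin-2-one; 13 3-bromoprop-1-yne (propargyl bromide)
Product: 15 (4R)-4-benzyl-3-[(2R)-2-Ar-pent-4-ynoyl]-1,3-oxazolidin-2-one, via sodium enolate 14 (not isolated)
Conditions: NaN(SiMe3)2, THF, −78 °C; then 13, −78 to −50 °C
Reagents that add atoms: none
Why: Evans asymmetric alkylation: the chelated Z-enolate 14 is attacked by propargyl bromide on the face opposite the C4 benzyl group, which with the (4R)-auxiliary sets C2 as R (aryl outranks propargyl, so the descriptor is opposite to that of the familiar alkyl case of the same topicity). Low temperature suppresses ketene formation and epimerisation.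

Step 7
Reactants: 15 (4R)-4-benzyl-3-[(2R)-2-Ar-pent-4-ynoyl]-1,3-oxazolidin-2-one
Product: 16 (2R)-2-Ar-pent-4-yn-1-ol
Conditions: LiBH4, MeOH (1 equiv), THF, 0 °C
Reagents that add atoms: none
Why: Reductive removal of the auxiliary: borohydride attacks the exocyclic imide carbonyl and gives the primary alcohol without touching C2, the alkyne or the alkenes; 10 is recovered.

Step 8
Reactants: 17 malonyl dichloride (two molecules)
Product: 20 6-chloro-4-hydroxy-2H-pyran-2-one, via pyranone acid chloride 18 (not isolated), via pyranone carboxylic acid 19 (not isolated)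
Conditions: neat, 25 °C, 4 d; then H2O, 1,4-dioxane, 20 to 70 °C
Reagents that add atoms: none
Why: Self-condensation of malonyl dichloride (C-acylation of one enolised molecule by a second, then enol O-acylation) gives the 2-pyranone 18. Water hydrolyses only the exocyclic acid chloride, and the vinylogous β-keto acid 19 loses CO2 on warming, while the ring C6–Cl of the acidic 4-hydroxypyranone survives.

Step 9
Reactants: 20 6-chloro-4-hydroxy-2H-pyran-2-one; 21 prenyl acetate
Product: 23 6-chloro-4-hydroxy-3-prenyl-2H-pyran-2-one, via sodium pyranolate 22 (not isolated)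
Conditions: NaH, THF, 0 °C; then 21, Pd(PPh3)4 (5 mol%), 25 to 50 °C; citric acid work-up
Reagents that add atoms: none
Why: Tsuji–Trost allylation: the soft pyranolate 22 attacks the π-prenyl palladium complex at its unsubstituted terminus, and any O-allyl product is re-ionised by zerovalent palladium, so the C3-prenyl compound should accumulate. C3, between the lactone carbonyl and the enol oxygen, is the only nucleophilic carbon of 22, which fixes the prenyl group next to the lactone carbonyl.

Step 10
Reactants: 23 6-chloro-4-hydroxy-3-prenyl-2H-pyran-2-one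
Product: 24 6-chloro-4-methoxy-3-prenyl-2H-pyran-2-one
Conditions: Me3SiCHN2, toluene/MeOH (4:1), 0 °C
Reagents that add atoms: (trimethylsilyl)diazomethane, C[Si](C)(C)C=[N+]=[N-]
Why: O-Methylation of the vinylogous acid with the diazomethane surrogate under neutral conditions should give the 4-methoxy-2-pyranone (any 2-methoxy-4-pyranone isomer is separable). It also turns C6–Cl into a vinylogous acyl chloride.

Step 11
Reactants: 16 (2R)-2-Ar-pent-4-yn-1-ol; 24 6-chloro-4-methoxy-3-prenyl-2H-pyran-2-one
Product: 26 4-methoxy-3-prenyl-6-{[(2R)-2-Ar-pent-4-yn-1-yl]oxy}-2H-pyran-2-one, via sodium alkoxide 25 (not isolated)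
Conditions: NaH, THF, 0 °C; then 24 (1.2 equiv), −78 to −30 °C
Reagents that add atoms: none
Why: Addition–elimination (vinylogous acyl substitution) of the primary alkoxide at C6, the chlorine-bearing terminus of the dienyl lactone. The lactone carbonyl is deactivated as a vinylogous carbonate by the 4-methoxy group and shielded by the C3 prenyl group, so C6 should be attacked. NaH deprotonates only the hydroxyl group, and low temperature with a slight excess of 24 limits attack of alkoxide on the product.

Step 12
Reactants: 26 4-methoxy-3-prenyl-6-{[(2R)-2-Ar-pent-4-yn-1-yl]oxy}-2H-pyran-2-one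
Product: 27 4-methoxy-3-prenyl-6-{[(2R)-2-Ar-5-(4,4,5,5-tetramethyl-1,3,2-dioxaborolan-2-yl)pent-4-yn-1-yl]oxy}-2H-pyran-2-one
Conditions: HBpin (1.5 equiv), [N(C6H3-4-Me-2-PiPr2)2]Ir(C8H14) (1 mol%), toluene, 25 °C
Reagents that add atoms: pinacolborane, CC1(C)OBOC1(C)C
Why: Dehydrogenative C(sp)–H borylation of the terminal alkyne by the amido-bis(phosphine) iridium pincer catalyst, a known reaction that is selective for alkyne C–H bonds over alkene hydroboration. It is placed last so that the water-sensitive alkynylboronate never meets alkoxide or hydride; 27 is used without chromatography.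

Step 13
Reactants: 27 4-methoxy-3-prenyl-6-{[(2R)-2-Ar-5-(4,4,5,5-tetramethyl-1,3,2-dioxaborolan-2-yl)pent-4-yn-1-yl]oxy}-2H-pyran-2-one
Product: 29 2-[(3R)-3-Ar-7-methoxy-6-prenyl-3,4-dihydro-2H-chromen-5-yl]-4,4,5,5-tetramethyl-1,3,2-dioxaborolane, via bridged lactone 28 (not isolated)
Conditions: o-xylene (0.01 M, degassed, dry), BHT (5 mol%), sealed tube, 150 °C
Reagents that add atoms: none
Why: Proposed new method: the 4,6-dialkoxy-2-pyranone of 27 is an electron-rich cyclic diene (C3=C4–C5=C6) and the alkynyl pinacol boronate a mildly electron-poor 2π partner, so a thermal normal-demand [4+2] cycloaddition across pyranone C3 and C6 should give the 2-oxabicyclo[2.2.2]octadienone 28, which at this temperature undergoes cycloreversion with loss of CO2 and aromatises to 29. The closest known reaction types are the intermolecular Diels–Alder/retro-Diels–Alder reaction of 2-pyranones with alkynylboronates, which gives arylboronates, and the intramolecular cycloaddition of 2-pyranones with tethered alkynes; their combination on a 6-alkoxy-2-pyranone has not been shown. Ring C closes as the six-membered tether ring (O1–C2–C3–C4 between pyranone C6 and the proximal alkyne carbon), and ring A closes as the new carbocycle, which becomes aromatic when the lactone bridge leaves as CO2. No stereocentre is created in 29: the two bridgehead centres of 28 are transient and both of its diastereomers converge on the same arene, while C3 is a spectator that is neither deprotonated nor ionised under neutral thermal conditions. The only selectivity needed is regiochemical, and the four-atom tether secures it, because bonding of pyranone C6 to the distal alkyne carbon would require a strained bridged ring; O1, the C7 methoxy group and the C6 prenyl group are therefore placed unambiguously and boron arrives at C5. High dilution disfavours bimolecular cycloaddition, degassing and BHT protect the two prenyl groups, and exclusion of water prevents protodeboronation of the alkynylboronate.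

Step 14
Reactants: 29 2-[(3R)-3-Ar-7-methoxy-6-prenyl-3,4-dihydro-2H-chromen-5-yl]-4,4,5,5-tetramethyl-1,3,2-dioxaborolane
Product: 30 (3R)-3-Ar-7-methoxy-6-prenyl-3,4-dihydro-2H-chromen-5-ol
Conditions: NaBO3·4H2O, THF/H2O (1:1), 25 °C
Reagents that add atoms: sodium perborate, [Na+].[O-]OB=O
Why: Oxidation of the arylboronate: perborate adds to boron and the aryl group migrates to oxygen at the same carbon. The mild, weakly basic medium leaves the alkenes and C3 untouched.

Step 15
Reactants: 30 (3R)-3-Ar-7-methoxy-6-prenyl-3,4-dihydro-2H-chromen-5-ol
Product: 31 (3R)-3-Ar-5,7-dimethoxy-6-prenyl-3,4-dihydro-2H-chromene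
Conditions: MeI, K2CO3, DMF, 25 °C
Reagents that add atoms: iodomethane, CI
Why: Williamson O-methylation of the hindered phenol, the only acidic group in 30.

Step 16
Reactants: 31 (3R)-3-Ar-5,7-dimethoxy-6-prenyl-3,4-dihydro-2H-chromene
Product: 32 5-[(3R)-5,7-dimethoxy-6-prenyl-3,4-dihydro-2H-chromen-3-yl]-2-methoxy-3-prenylcyclohexa-2,5-diene-1,4-dione
Conditions: (NH4)2Ce(NO3)6 (2.2 equiv), MeCN/H2O (2:1), −10 to 0 °C
Reagents that add atoms: water, O
Why: Oxidative demethylation by tetravalent cerium: the 1,2,4-trioxygenated ring B has the lowest oxidation potential and a para pair of methoxy groups (C2', C5'), so two one-electron oxidations with capture of water should give the methoxy-para-quinone, whereas the 1,3,5-trioxygenated ring A has no para pair. Low temperature and a near-stoichiometric charge of oxidant are used to spare ring A and the alkenes.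

Step 17
Reactants: 32 5-[(3R)-5,7-dimethoxy-6-prenyl-3,4-dihydro-2H-chromen-3-yl]-2-methoxy-3-prenylcyclohexa-2,5-diene-1,4-dione
Product: 33 5-[(3R)-5,7-dimethoxy-6-prenyl-3,4-dihydro-2H-chromen-3-yl]-2-hydroxy-3-prenylcyclohexa-2,5-diene-1,4-dione (CNP0241224.1)
Conditions: 0.5 M NaOH, THF/H2O, 0 °C, argon; then 1 M HCl
Reagents that add atoms: sodium hydroxide, [Na+].[OH-]
Why: Hydrolysis of the vinylogous methyl ester by addition of hydroxide at C4' and loss of methoxide; the product forms a stabilised hydroxyquinone anion. Cold, brief, oxygen-free treatment is used because C3–H is vinylogously acidic in the quinone.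

## Compound list

1 | 1,2,4-trimethoxybenzene | COc1ccc(OC)c(OC)c1 | starting material
2 | 1-bromo-3-methylbut-2-ene (prenyl bromide) | CC(C)=CCBr | starting material
3 | (2,3,6-trimethoxyphenyl)lithium | [Li]c1c(OC)ccc(OC)c1OC | intermediate
4 | 1,2,4-trimethoxy-3-prenylbenzene | COc1ccc(OC)c(CC=C(C)C)c1OC | intermediate
5 | N,N-dimethyl-(2,4,5-trimethoxy-3-prenylphenyl)methaniminium chloride | C[N+](C)=Cc1cc(OC)c(OC)c(CC=C(C)C)c1OC.[Cl-] | intermediate
6 | 2,4,5-trimethoxy-3-prenylbenzaldehyde | O=Cc1cc(OC)c(OC)c(CC=C(C)C)c1OC | intermediate
7 | N-{2-Ar-1-[(4-methylphenyl)sulfonyl]ethenyl}formamide | O=CNC(=Cc1cc(OC)c(OC)c(CC=C(C)C)c1OC)S(=O)(=O)c1ccc(C)cc1 | intermediate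
8 | (2,4,5-trimethoxy-3-prenylphenyl)acetonitrile | N#CCc1cc(OC)c(OC)c(CC=C(C)C)c1OC | intermediate
9 | (2,4,5-trimethoxy-3-prenylphenyl)acetic acid | OC(=O)Cc1cc(OC)c(OC)c(CC=C(C)C)c1OC | intermediate
10 | (4R)-4-benzyl-1,3-oxazolidin-2-one | O=C1N[C@H](Cc2ccccc2)CO1 | starting material
11 | 2,2-dimethylpropanoic (2,4,5-trimethoxy-3-prenylphenyl)acetic anhydride | CC(C)(C)C(=O)OC(=O)Cc1cc(OC)c(OC)c(CC=C(C)C)c1OC | intermediate
12 | (4R)-4-benzyl-3-[(2,4,5-trimethoxy-3-prenylphenyl)acetyl]-1,3-oxazolidin-2-one | O=C(Cc1cc(OC)c(OC)c(CC=C(C)C)c1OC)N1[C@H](Cc2ccccc2)COC1=O | intermediate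
13 | 3-bromoprop-1-yne (propargyl bromide) | C#CCBr | starting material
14 | sodium (Z)-enolate of 12 | [Na+].[O-]/C(=C\c1cc(OC)c(OC)c(CC=C(C)C)c1OC)N1[C@H](Cc2ccccc2)COC1=O | intermediate
15 | (4R)-4-benzyl-3-[(2R)-2-(2,4,5-trimethoxy-3-prenylphenyl)pent-4-ynoyl]-1,3-oxazolidin-2-one | C#CC[C@H](c1cc(OC)c(OC)c(CC=C(C)C)c1OC)C(=O)N1[C@H](Cc2ccccc2)COC1=O | intermediate
16 | (2R)-2-(2,4,5-trimethoxy-3-prenylphenyl)pent-4-yn-1-ol | C#CC[C@H](c1cc(OC)c(OC)c(CC=C(C)C)c1OC)CO | intermediate
17 | malonyl dichloride (propanedioyl dichloride) | O=C(Cl)CC(=O)Cl | starting material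
18 | 6-chloro-4-hydroxy-2-oxo-2H-pyran-3-carbonyl chloride | O=C(Cl)C1=C(O)C=C(Cl)OC1=O | intermediate
19 | 6-chloro-4-hydroxy-2-oxo-2H-pyran-3-carboxylic acid | OC(=O)C1=C(O)C=C(Cl)OC1=O | intermediate
20 | 6-chloro-4-hydroxy-2H-pyran-2-one | OC1=CC(=O)OC(Cl)=C1 | intermediate
21 | 3-methylbut-2-en-1-yl acetate (prenyl acetate) | CC(=O)OCC=C(C)C | starting material
22 | sodium 6-chloro-2-oxo-2H-pyran-4-olate | [Na+].[O-]C1=CC(=O)OC(Cl)=C1 | intermediate
23 | 6-chloro-4-hydroxy-3-prenyl-2H-pyran-2-one | CC(C)=CCC1=C(O)C=C(Cl)OC1=O | intermediate
24 | 6-chloro-4-methoxy-3-prenyl-2H-pyran-2-one | COC1=C(CC=C(C)C)C(=O)OC(Cl)=C1 | intermediate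
25 | sodium (2R)-2-(2,4,5-trimethoxy-3-prenylphenyl)pent-4-yn-1-olate | C#CC[C@H](c1cc(OC)c(OC)c(CC=C(C)C)c1OC)C[O-].[Na+] | intermediate
26 | 4-methoxy-3-prenyl-6-{[(2R)-2-(2,4,5-trimethoxy-3-prenylphenyl)pent-4-yn-1-yl]oxy}-2H-pyran-2-one | C#CC[C@H](c1cc(OC)c(OC)c(CC=C(C)C)c1OC)COC1=CC(OC)=C(CC=C(C)C)C(=O)O1 | intermediate
27 | 4-methoxy-3-prenyl-6-{[(2R)-5-(4,4,5,5-tetramethyl-1,3,2-dioxaborolan-2-yl)-2-(2,4,5-trimethoxy-3-prenylphenyl)pent-4-yn-1-yl]oxy}-2H-pyran-2-one | CC1(C)OB(C#CC[C@H](c2cc(OC)c(OC)c(CC=C(C)C)c2OC)COC2=CC(OC)=C(CC=C(C)C)C(=O)O2)OC1(C)C | intermediate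
28 | bridged lactone cycloadduct (2-oxabicyclo[2.2.2]octa-5,7-dien-3-one fused to ring C; C3 is R, both bridgehead diastereomers) | O=C1OC23OC[C@@H](c4cc(OC)c(OC)c(CC=C(C)C)c4OC)CC2=C(B4OC(C)(C)C(C)(C)O4)C1(CC=C(C)C)C(OC)=C3 | intermediate
29 | 2-[(3R)-7-methoxy-6-prenyl-3-(2,4,5-trimethoxy-3-prenylphenyl)-3,4-dihydro-2H-chromen-5-yl]-4,4,5,5-tetramethyl-1,3,2-dioxaborolane | COc1cc2c(c(B3OC(C)(C)C(C)(C)O3)c1CC=C(C)C)C[C@H](c1cc(OC)c(OC)c(CC=C(C)C)c1OC)CO2 | intermediate
30 | (3R)-7-methoxy-6-prenyl-3-(2,4,5-trimethoxy-3-prenylphenyl)-3,4-dihydro-2H-chromen-5-ol | COc1cc2c(c(O)c1CC=C(C)C)C[C@H](c1cc(OC)c(OC)c(CC=C(C)C)c1OC)CO2 | intermediate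
31 | (3R)-5,7-dimethoxy-6-prenyl-3-(2,4,5-trimethoxy-3-prenylphenyl)-3,4-dihydro-2H-chromene | COc1cc2c(c(OC)c1CC=C(C)C)C[C@H](c1cc(OC)c(OC)c(CC=C(C)C)c1OC)CO2 | intermediate
32 | 5-[(3R)-5,7-dimethoxy-6-prenyl-3,4-dihydro-2H-chromen-3-yl]-2-methoxy-3-prenylcyclohexa-2,5-diene-1,4-dione | COc1cc2c(c(OC)c1CC=C(C)C)C[C@H](C1=CC(=O)C(OC)=C(CC=C(C)C)C1=O)CO2 | intermediate
33 | 5-[(3R)-5,7-dimethoxy-6-prenyl-3,4-dihydro-2H-chromen-3-yl]-2-hydroxy-3-prenylcyclohexa-2,5-diene-1,4-dione (CNP0241224.1) | COc1cc2c(c(OC)c1CC=C(C)C)C[C@H](C1=CC(=O)C(O)=C(CC=C(C)C)C1=O)CO2 | target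

## Step count and least certain steps

Total step count: 17. Longest linear sequence: 14 steps (steps 1 to 7 and 11 to 17); steps 8 to 10 form the convergent branch.

Step 13 (key step, the only step beyond known chemistry).
- What may go wrong: the cycloaddition may be too slow at temperatures that 27 tolerates. Protodeboronation of the alkynylboronate by traces of water, or thermal retro-ene loss of the 6-alkoxy group (C3–H is a β-hydrogen of that enol ether), could then outrun ring formation.
- Fallback (known chemistry, the benzannulation of alternative 2), from 16 back to 31: silylation of 16 (TBSCl, imidazole) gives the tert-butyldimethylsilyl ether F1. Deprotonation (n-BuLi), oxidation of the acetylide with LiOOt-Bu and trapping of the ynolate with TIPSOTf give A4. Heating A4 with A3 (made by alkylating the lithium enolate of the parent methoxycyclobutenone with 2) in toluene at 80 to 110 °C gives A5. Methylation (MeI, K2CO3) gives the C5 methyl ether F2, Bu4NF removes both silyl groups to give the phenol alcohol F3, and Mitsunobu etherification (PPh3, DIAD) closes ring C to 31.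

Step 11.
- What may go wrong: the alkoxide may attack the lactone carbonyl instead of C6, with ring opening and loss of the regiochemical assignment, or may add to the product once it has formed.
- Fallback, from 24 back to 26, with the roles of the partners reversed: mild hydrolysis of 24 (aq NaHCO3, THF, then acidification) gives the 6-hydroxypyranone F4 (the enol form of the corresponding glutaconic anhydride). Mitsunobu coupling of this acidic enol with 16 (PPh3, DIAD) alkylates oxygen at the primary carbinol carbon without any free alkoxide. The oxygen remote from the prenyl group is the less hindered one; the regioisomeric ether would have to be separated.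

Step 9.
- What may go wrong: oxidative addition of zerovalent palladium into C6–Cl may compete, and double or O-allylation may consume material.
- Fallback, from 20 back to 24, avoiding allylpalladium chemistry: Mitsunobu etherification of 20 with allyl alcohol gives the 4-allyl ether F5. Claisen rearrangement (toluene, 110 °C) can deliver the allyl group only to C3, because only C3=C4 is an enol ether double bond, giving the 3-allyl-4-hydroxypyranone F6. Me3SiCHN2 gives the 3-allyl-4-methoxypyranone F7, and cross-metathesis with 2-methylbut-2-ene (second-generation Grubbs catalyst) turns allyl into prenyl, which is 24.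

Step 12.
- What may go wrong: catalyst inhibition by the pyranone, hydroboration of the lactone carbonyl, or hydrolysis of the alkynylboronate during isolation.
- Fallback, from 26 back to 27, by stoichiometric metalation: LiN(i-Pr)2 (THF, −78 °C) and 2-isopropoxy-4,4,5,5-tetramethyl-1,3,2-dioxaborolane give the lithium alkynyl(isopropoxy)borate F8, from which anhydrous HCl in Et2O (−78 °C) releases 27.

Step 16.
- What may go wrong: electron transfer from ring A, nitration at C8, or oxidative attack on the prenyl alkenes.
- Fallback, from 31 back to 32, under potential control: anodic oxidation of 31 in MeOH/KOH at a platinum anode, held at the potential of ring B, gives the quinone bis(dimethyl ketal) F9; mild aqueous AcOH hydrolyses it to 32.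

Step 17.
- What may go wrong: base-induced tautomerisation of the alkylquinone to a quinone methide would erode the configuration at C3, and the quinone may decompose in alkali.
- Fallback, from 32 directly to 33, cleaving the O–CH3 bond instead of the ring C4'–O bond: MgBr2·OEt2 (toluene/Et2O, 25 to 40 °C) chelates O4' and the C5' carbonyl, and bromide removes the methyl group by SN2 attack without any base. No new compound is isolated.

## Further compounds

F1 | step 13 | tert-butyl(dimethyl){[(2R)-2-(2,4,5-trimethoxy-3-prenylphenyl)pent-4-yn-1-yl]oxy}silane | C#CC[C@H](c1cc(OC)c(OC)c(CC=C(C)C)c1OC)CO[Si](C)(C)C(C)(C)C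
F2 | step 13 | C5 methyl ether of A5: tert-butyl{[(2R)-3-{2,4-dimethoxy-3-prenyl-6-[(triisopropylsilyl)oxy]phenyl}-2-(2,4,5-trimethoxy-3-prenylphenyl)propyl]oxy}dimethylsilane | COc1cc(O[Si](C(C)C)(C(C)C)C(C)C)c(C[C@H](c2cc(OC)c(OC)c(CC=C(C)C)c2OC)CO[Si](C)(C)C(C)(C)C)c(OC)c1CC=C(C)C
F3 | step 13 | 2-[(2R)-3-hydroxy-2-(2,4,5-trimethoxy-3-prenylphenyl)propyl]-3,5-dimethoxy-4-prenylphenol | COc1cc(O)c(C[C@H](c2cc(OC)c(OC)c(CC=C(C)C)c2OC)CO)c(OC)c1CC=C(C)C
F4 | step 11 | 6-hydroxy-4-methoxy-3-prenyl-2H-pyran-2-one | COC1=C(CC=C(C)C)C(=O)OC(O)=C1
F5 | step 9 | 6-chloro-4-(prop-2-en-1-yloxy)-2H-pyran-2-one | C=CCOC1=CC(=O)OC(Cl)=C1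
F6 | step 9 | 6-chloro-4-hydroxy-3-(prop-2-en-1-yl)-2H-pyran-2-one | C=CCC1=C(O)C=C(Cl)OC1=O
F7 | step 9 | 6-chloro-4-methoxy-3-(prop-2-en-1-yl)-2H-pyran-2-one | C=CCC1=C(OC)C=C(Cl)OC1=O
F8 | step 12 | lithium isopropoxy(pinacolato){(4R)-5-[(4-methoxy-2-oxo-3-prenyl-2H-pyran-6-yl)oxy]-4-(2,4,5-trimethoxy-3-prenylphenyl)pent-1-yn-1-yl}borate | [Li+].CC(C)O[B-]1(C#CC[C@H](c2cc(OC)c(OC)c(CC=C(C)C)c2OC)COC2=CC(OC)=C(CC=C(C)C)C(=O)O2)OC(C)(C)C(C)(C)O1
F9 | step 16 | (3R)-5,7-dimethoxy-3-(3,3,4,6,6-pentamethoxy-5-prenylcyclohexa-1,4-dien-1-yl)-6-prenyl-3,4-dihydro-2H-chromene | COc1cc2c(c(OC)c1CC=C(C)C)C[C@H](C1=CC(OC)(OC)C(OC)=C(CC=C(C)C)C1(OC)OC)CO2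
F0 | step 17 | none | none
A1 | alternative 1 | (3R)-3-{2,5-dimethoxy-4-[(2-methylbut-3-en-2-yl)oxy]phenyl}-7-methoxy-5-[(2-methylbut-3-en-2-yl)oxy]-3,4-dihydro-2H-chromene | COc1cc2c(c(OC(C)(C)C=C)c1)C[C@H](c1cc(OC)c(OC(C)(C)C=C)cc1OC)CO2
A2 | alternative 1 | (3R)-3-(4-hydroxy-2,5-dimethoxy-3-prenylphenyl)-7-methoxy-6-prenyl-3,4-dihydro-2H-chromen-5-ol | COc1cc2c(c(O)c1CC=C(C)C)C[C@H](c1cc(OC)c(O)c(CC=C(C)C)c1OC)CO2
A3 | alternative 2 | 3-methoxy-4-prenylcyclobut-2-en-1-one | COC1=CC(=O)C1CC=C(C)C
A4 | alternative 2 | triisopropyl{[(4R)-5-[(tert-butyldimethylsilyl)oxy]-4-(2,4,5-trimethoxy-3-prenylphenyl)pent-1-yn-1-yl]oxy}silane | CC(C)[Si](OC#CC[C@H](c1cc(OC)c(OC)c(CC=C(C)C)c1OC)CO[Si](C)(C)C(C)(C)C)(C(C)C)C(C)C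
A5 | alternative 2 | 2-[(2R)-3-[(tert-butyldimethylsilyl)oxy]-2-(2,4,5-trimethoxy-3-prenylphenyl)propyl]-5-methoxy-6-prenyl-3-[(triisopropylsilyl)oxy]phenol | COc1cc(O[Si](C(C)C)(C(C)C)C(C)C)c(C[C@H](c2cc(OC)c(OC)c(CC=C(C)C)c2OC)CO[Si](C)(C)C(C)(C)C)c(O)c1CC=C(C)C
A6 | alternative 3 | 3-methoxy-4-prenylcyclobut-3-ene-1,2-dione | COC1=C(CC=C(C)C)C(=O)C1=O
A7 | alternative 3 | (3R)-3-ethynyl-5,7-dimethoxy-6-prenyl-3,4-dihydro-2H-chromene | COc1cc2c(c(OC)c1CC=C(C)C)C[C@H](C#C)CO2
A8 | alternative 3 | 4-{[(3R)-5,7-dimethoxy-6-prenyl-3,4-dihydro-2H-chromen-3-yl]ethynyl}-4-hydroxy-3-methoxy-2-prenylcyclobut-2-en-1-one | COc1cc2c(c(OC)c1CC=C(C)C)C[C@H](C#CC1(O)C(OC)=C(CC=C(C)C)C1=O)CO2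
A9 | alternative 3 | 5-[(3R)-5,7-dimethoxy-6-prenyl-3,4-dihydro-2H-chromen-3-yl]-2-methoxy-3-prenylcyclohexa-2,5-diene-1,4-dione (identical with 32) | COc1cc2c(c(OC)c1CC=C(C)C)C[C@H](C1=CC(=O)C(OC)=C(CC=C(C)C)C1=O)CO2
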